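**Plan**

- Numbering: C1 is the tertiary carbinol bearing C7H2OBz, C2 is CHOH, C3 is CHOBz, C4=C5 is the alkene and C6 is the ketone. These locants are kept in the names of all intermediates after the spiro adduct.
- Feature: O–C1–C7 is the O–Cα–C(carboxyl) unit of a 2-oxyacrylate. C1 adjoins oxygenated C2 with both oxygens cis, so the carbocycle maps onto a [4+2] adduct of C6=C1 with a 1-oxydiene C2–C5.
- Cuts, in order: acetonide off, C6=O back to CH2, benzoates off, C3–OH/C4=C5 back to a C3=C4 alkene through its epoxide, C7 back to an ester, then C1–C2 and C5–C6 together.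
- Forward: the dioxolanone ring is built first and the six-membered ring closes on it as a spirocycle. The auxiliary ring is then opened and a C1/C2 acetonide takes its place until the last step.
- Stereochemistry: (S)-lactic acid sets the acetal carbon, and its tert-butyl group sets C1 by facial shielding. Exo topology with the E diene sets C2. Epoxidation anti to the acetonide with anti opening at C4 sets C3.

Key step: step 4

Assumption: bought 1-acetoxybuta-1,3-diene is an E/Z mixture. Only the E isomer reaches the reactive s-cis form, so the mixture is used in excess and counted as the E diene.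

**Route**

Step 1
Reactants: 1 (S)-lactic acid; 2 pivalaldehyde
Product: 3 (2S,5S)-2-tert-butyl-5-methyl-1,3-dioxolan-4-one (tert-butyl and methyl cis)
Conditions: p-TsOH (cat.), pentane, reflux, Dean–Stark trap; crystallisation from pentane, −78 °C
Reagents that add atoms: none
Why: Acid-catalysed acetalisation with azeotropic removal of water equilibrates towards the cis isomer, so the lactic acid centre sets the acetal carbon as S, and crystallisation should remove the trans isomer, whose acetal carbon has the opposite sense and would lower the enantiopurity of the dienophile.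

Step 2
Reactants: 3 (2S,5S)-2-tert-butyl-5-methyl-1,3-dioxolan-4-one
Product: 4 (2R,5R)-5-bromo-2-tert-butyl-5-methyl-1,3-dioxolan-4-one (bromine trans to tert-butyl)
Conditions: NBS, AIBN (cat.), CCl4, reflux
Reagents that add atoms: N-bromosuccinimide, O=C1CCC(=O)N1Br
Why: Wohl–Ziegler radical bromination takes the captodatively weakened C5–H between ring oxygen and carbonyl and leaves the acetal centre untouched, and the configuration at C5 does not matter because step 3 erases it.

Step 3
Reactants: 4 (2R,5R)-5-bromo-2-tert-butyl-5-methyl-1,3-dioxolan-4-one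
Product: 5 (S)-2-tert-butyl-5-methylene-1,3-dioxolan-4-one
Conditions: Et3N, CH2Cl2, 0 °C to rt
Reagents that add atoms: none
Why: E2 dehydrobromination can use only the methyl hydrogens, so the exocyclic alkene forms and the acetal carbon remains as the sole stereocentre.

Step 4
Reactants: 5 (S)-2-tert-butyl-5-methylene-1,3-dioxolan-4-one; 6 (E)-1-acetoxybuta-1,3-diene
Product: 7 (2S,5R,6S)-2-tert-butyl-4-oxo-1,3-dioxaspiro[4.5]dec-7-en-6-yl acetate (ring oxygen on the spiro carbon cis to the acetoxy group)
Conditions: 6 (3 equiv), BHT (cat.), toluene, sealed tube, 110 °C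
Reagents that add atoms: none
Why: A concerted, suprafacial normal-electron-demand Diels–Alder reaction joins C5 to C6 and C2 to C1 in one event, the closest known reaction type being the thermal exo-selective cycloaddition of 5-methylene-1,3-dioxolan-4-ones to cyclic and acyclic dienes. The cyclohexene ring closes by intermolecular [4+2] annulation onto the exocyclic alkene, so that C1 becomes the spiro atom shared with the dioxolanone. The reaction needs ortho regiochemistry, which is secured by matching the largest HOMO coefficient of 6 (its unsubstituted terminus, C5) with the largest LUMO coefficient of 5 (its methylene carbon, C6), leaving the acetoxy-bearing carbon to bond to C1. C1 is set by the tert-butyl group on the acetal carbon, which covers one face of the flat dienophile and sends the diene to the other. C2 is set relative to C1 by exo topology: the lactone carbonyl, locked s-cis to the alkene, avoids the diene for dipolar and steric reasons, so the ring oxygen lies endo and finishes cis to the outward acetoxy group of the E diene. BHT holds back radical polymerisation of the captodative alkene, and minor endo or facial isomers should be removable by chromatography.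

Step 5
Reactants: 7 (2S,5R,6S)-2-tert-butyl-4-oxo-1,3-dioxaspiro[4.5]dec-7-en-6-yl acetate
Product: 8 methyl (1R,2S)-1,2-dihydroxycyclohex-3-ene-1-carboxylate
Conditions: NaOMe (cat.), MeOH, 0 °C to rt
Reagents that add atoms: methanol, CO
Why: In a Zemplén-type transesterification methoxide opens the activated acylal carbonyl, the hemiacetal alkoxide collapses with loss of pivalaldehyde and the allylic acetate is exchanged in the same pot, with no bond to a stereocentre broken.

Step 6
Reactants: 8 methyl (1R,2S)-1,2-dihydroxycyclohex-3-ene-1-carboxylate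
Product: 9 methyl (1R,2S)-1,2-(isopropylidenedioxy)cyclohex-3-ene-1-carboxylate
Conditions: 2,2-dimethoxypropane, p-TsOH (cat.), CH2Cl2, rt
Reagents that add atoms: 2,2-dimethoxypropane, COC(C)(C)OC
Why: In this acid-catalysed transacetalisation C7 is still an ester, so only the cis C1/C2 diol can be bridged, which avoids the competition from a C1/C7 spiro acetonide that a free triol would show.

Step 7
Reactants: 9 methyl (1R,2S)-1,2-(isopropylidenedioxy)cyclohex-3-ene-1-carboxylate
Product: 10 [(1S,2S)-1,2-(isopropylidenedioxy)cyclohex-3-en-1-yl]methanol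
Conditions: LiAlH4, THF, 0 °C; aqueous work-up
Reagents that add atoms: none
Why: This is a standard hydride reduction of an ester without alpha hydrogen, and the isolated alkene and the acetonide are inert to it.

Step 8
Reactants: 10 [(1S,2S)-1,2-(isopropylidenedioxy)cyclohex-3-en-1-yl]methanol
Product: 11 [(1S,2S,3R,4R)-3,4-epoxy-1,2-(isopropylidenedioxy)cyclohexyl]methanol (epoxide oxygen on the face of C7, anti to the acetonide)
Conditions: mCPBA, CH2Cl2, 0 °C to rt
Reagents that add atoms: 3-chloroperbenzoic acid, O=C(OO)c1cccc(Cl)c1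
Why: In this Prilezhaev epoxidation the cis-fused acetonide shields the face of the C1 and C2 oxygens while the C7 hydroxyl on the other face can hydrogen-bond to the peracid, so oxygen should arrive anti to the C2 oxygen and set C3 and C4.

Step 9
Reactants: 11 [(1S,2S,3R,4R)-3,4-epoxy-1,2-(isopropylidenedioxy)cyclohexyl]methanol
Product: 14 (1S,2S,3R)-1-(hydroxymethyl)-1,2-O-isopropylidenecyclohex-4-ene-1,2,3-triol, via hydroxy selenide 12 (not isolated), via selenoxide 13 (not isolated)
Conditions: (PhSe)2, NaBH4, EtOH, rt to reflux; then THF, 30% H2O2, 0 °C to rt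
Reagents that add atoms: diphenyl diselenide, c1ccc(cc1)[Se][Se]c1ccccc1 (PhSe of 12 and 13, lost again before 14); hydrogen peroxide, OO (selenoxide oxygen of 13, lost again before 14)
Why: In this organoselenium epoxide-to-allylic-alcohol transposition the soft selenolate opens the epoxide by SN2 at C4, the carbon remote from the electron-withdrawing C2 oxygen, which leaves the C3–O bond and its configuration intact, and the selenoxide then undergoes syn elimination away from the carbinol carbon to place the alkene at C4=C5.

Step 10
Reactants: 14 (1S,2S,3R)-1-(hydroxymethyl)-1,2-O-isopropylidenecyclohex-4-ene-1,2,3-triol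
Product: 15 [(1S,2S,3R)-3-(benzoyloxy)-1,2-(isopropylidenedioxy)cyclohex-4-en-1-yl]methyl benzoate
Conditions: BzCl (2.5 equiv), pyridine, DMAP (cat.), CH2Cl2, 0 °C to rt
Reagents that add atoms: benzoyl chloride, O=C(Cl)c1ccccc1
Why: DMAP-catalysed acylation meets only two free hydroxyls, at C3 and C7, and these are the two that carry benzoates in the target, so no selectivity is required.

Step 11
Reactants: 15 [(1S,2S,3R)-3-(benzoyloxy)-1,2-(isopropylidenedioxy)cyclohex-4-en-1-yl]methyl benzoate
Product: 17 [(1S,2S,3R)-3-(benzoyloxy)-1,2-(isopropylidenedioxy)-6-oxocyclohex-4-en-1-yl]methyl benzoate (zeylenone 1,2-acetonide), via C6 allylic alcohol 16 (not isolated)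
Conditions: SeO2, 1,4-dioxane, 80 °C; then Dess–Martin periodinane, CH2Cl2, rt
Reagents that add atoms: selenium dioxide, O=[Se]=O
Why: In the Riley allylic oxidation the ene reaction and [2,3]-sigmatropic shift return oxygen to the carbon that lost hydrogen, so the alkene cannot transpose as it can in radical oxidations, C6–H is preferred because the benzoate deactivates C3–H, and the Dess–Martin oxidation erases the new carbinol centre.

Step 12
Reactants: 17 zeylenone 1,2-acetonide
Product: 18 zeylenone, [(1S,5R,6S)-5-(benzoyloxy)-1,6-dihydroxy-2-oxocyclohex-3-en-1-yl]methyl benzoate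
Conditions: TFA–H2O (9:1), CH2Cl2, 0 °C to rt
Reagents that add atoms: none
Why: Acid-catalysed acetal hydrolysis breaks only the bonds to the isopropylidene carbon, so C1 and C2 keep their oxygens and configuration, and cold aqueous acid should be too mild for benzoyl migration or elimination.

**Compound list**

1 | (S)-lactic acid | C[C@H](O)C(=O)O | starting material
2 | pivalaldehyde | CC(C)(C)C=O | starting material
3 | (2S,5S)-2-tert-butyl-5-methyl-1,3-dioxolan-4-one | O=C1O[C@@H](C(C)(C)C)O[C@H]1C | intermediate
4 | (2R,5R)-5-bromo-2-tert-butyl-5-methyl-1,3-dioxolan-4-one | O=C1O[C@@H](C(C)(C)C)O[C@]1(C)Br | intermediate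
5 | (S)-2-tert-butyl-5-methylene-1,3-dioxolan-4-one | O=C1O[C@@H](C(C)(C)C)OC1=C | intermediate
6 | (E)-1-acetoxybuta-1,3-diene | CC(=O)O/C=C/C=C | starting material
7 | (2S,5R,6S)-2-tert-butyl-4-oxo-1,3-dioxaspiro[4.5]dec-7-en-6-yl acetate | O=C1O[C@@H](C(C)(C)C)O[C@@]12CCC=C[C@@H]2OC(C)=O | intermediate
8 | methyl (1R,2S)-1,2-dihydroxycyclohex-3-ene-1-carboxylate | COC(=O)[C@@]1(O)CCC=C[C@@H]1O | intermediate
9 | methyl (1R,2S)-1,2-(isopropylidenedioxy)cyclohex-3-ene-1-carboxylate | COC(=O)[C@@]12CCC=C[C@@H]1OC(C)(C)O2 | intermediate
10 | [(1S,2S)-1,2-(isopropylidenedioxy)cyclohex-3-en-1-yl]methanol | OC[C@@]12CCC=C[C@@H]1OC(C)(C)O2 | intermediate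
11 | [(1S,2S,3R,4R)-3,4-epoxy-1,2-(isopropylidenedioxy)cyclohexyl]methanol | OC[C@@]12CC[C@H]3O[C@H]3[C@@H]1OC(C)(C)O2 | intermediate
12 | (1S,2S,3S,4S)-1-(hydroxymethyl)-1,2-O-isopropylidene-4-(phenylselanyl)cyclohexane-1,2,3-triol | OC[C@@]12CC[C@H]([Se]c3ccccc3)[C@@H](O)[C@@H]1OC(C)(C)O2 | intermediate
13 | selenoxide of 12 (configuration at selenium undefined) | OC[C@@]12CC[C@H]([Se](=O)c3ccccc3)[C@@H](O)[C@@H]1OC(C)(C)O2 | intermediate
14 | (1S,2S,3R)-1-(hydroxymethyl)-1,2-O-isopropylidenecyclohex-4-ene-1,2,3-triol | OC[C@@]12CC=C[C@@H](O)[C@@H]1OC(C)(C)O2 | intermediate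
15 | [(1S,2S,3R)-3-(benzoyloxy)-1,2-(isopropylidenedioxy)cyclohex-4-en-1-yl]methyl benzoate | O=C(OC[C@@]12CC=C[C@@H](OC(=O)c3ccccc3)[C@@H]1OC(C)(C)O2)c1ccccc1 | intermediate
16 | [(1R,2S,3R)-3-(benzoyloxy)-6-hydroxy-1,2-(isopropylidenedioxy)cyclohex-4-en-1-yl]methyl benzoate (C6 left open, both epimers converge on 17) | O=C(OC[C@@]12C(O)C=C[C@@H](OC(=O)c3ccccc3)[C@@H]1OC(C)(C)O2)c1ccccc1 | intermediate
17 | [(1S,2S,3R)-3-(benzoyloxy)-1,2-(isopropylidenedioxy)-6-oxocyclohex-4-en-1-yl]methyl benzoate | O=C(OC[C@@]12C(=O)C=C[C@@H](OC(=O)c3ccccc3)[C@@H]1OC(C)(C)O2)c1ccccc1 | intermediate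
18 | zeylenone | O=C(OC[C@@]1(O)C(=O)C=C[C@@H](OC(=O)c2ccccc2)[C@@H]1O)c1ccccc1 | target

Total step count: 12. Longest linear sequence: 12 steps (1 to 18); the diene 6 is bought.

**Steps most likely to fail**

**Step 11.**
- Risk: the ene reaction of SeO2 may be too slow on an alkene that the allylic benzoate deactivates and the quaternary C1 crowds. Acid-induced loss of the acetonide or attack at C3–H could then take over.
- The fallback sets out from 15 and brings both oxygens in by a cycloaddition whose topology fixes their positions.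
- Palladium(0)-catalysed 1,4-elimination of the allylic benzoate (Pd(PPh3)4, Et3N, dioxane, reflux) should give [(1S,2S)-1,2-(isopropylidenedioxy)cyclohexa-3,5-dien-1-yl]methyl benzoate F1. The metal sits anti to the leaving group and finds a syn hydrogen only on C6.
- Sensitised photooxygenation (O2, tetraphenylporphyrin, light, CH2Cl2, low temperature) adds singlet oxygen across C3 and C6 on the face away from the acetonide. This gives the 3,6-endoperoxide F2.
- Thiourea in MeOH cleaves the O–O bond to the cis-ene-3,6-diol F3.
- One equivalent of BzCl in pyridine at low temperature should acylate the C3 hydroxyl in preference to the C6 hydroxyl next to the quaternary carbon.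
- The route is rejoined at 16, as a single C6 epimer, and the Dess–Martin half of step 11 carries it to 17.

**Step 4.**
- Risk: at the temperature the weakly donating acetoxy diene needs, radical polymerisation of the dienophile may outrun cycloaddition, and exo and facial selectivity may erode.
- The fallback sets out from 5 and keeps the same two bond formations, but changes the donor on the diene.
- Bought (E)-1-(trimethylsilyloxy)buta-1,3-diene (C=C/C=C/O[Si](C)(C)C) is more electron-rich and should react well below 110 °C. The product would be (2S,5R,6S)-2-tert-butyl-6-(trimethylsilyloxy)-1,3-dioxaspiro[4.5]dec-7-en-4-one F4.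
- Catalytic NaOMe in MeOH opens the dioxolanone and removes the silyl group together. The route is rejoined at 8.

**Step 9.**
- Risk: the selenolate may open the epoxide at C3 if the trans-diaxial (Fürst–Plattner) preference of the acetonide-locked ring overrides the inductive bias. Any incomplete facial selectivity from step 8 would also surface here.
- The fallback sets out from 7 and delivers the C3 oxygen intramolecularly from C7, which lies on the required face.
- LiOH in aqueous THF gives (1R,2S)-1,2-dihydroxycyclohex-3-ene-1-carboxylic acid F5.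
- Iodolactonisation (I2, KI, NaHCO3, water/CH2Cl2) closes the C7–O–C3 gamma-lactone with iodine anti at C4. The product is 1,8-dihydroxy-4-iodo-6-oxabicyclo[3.2.1]octan-7-one F6.
- DBU in refluxing toluene removes HI towards C5 to give 1,8-dihydroxy-6-oxabicyclo[3.2.1]oct-3-en-7-one F7.
- NaOMe in MeOH opens the lactone to methyl (1R,2S,3R)-1,2,3-trihydroxycyclohex-4-ene-1-carboxylate F8.
- 2,2-Dimethoxypropane with catalytic acid bridges the only cis diol, giving methyl (1R,2S,3R)-3-hydroxy-1,2-(isopropylidenedioxy)cyclohex-4-ene-1-carboxylate F9.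
- LiAlH4 reduces the ester, and the route is rejoined at 14.

**Further compounds**

F1 | step 11 | [(1S,2S)-1,2-(isopropylidenedioxy)cyclohexa-3,5-dien-1-yl]methyl benzoate | O=C(OC[C@@]12C=CC=C[C@@H]1OC(C)(C)O2)c1ccccc1
F2 | step 11 | [3,6-epidioxy-1,2-(isopropylidenedioxy)cyclohex-4-en-1-yl]methyl benzoate, O–O bridge anti to the acetonide | O=C(OC[C@@]12[C@@H]3C=C[C@@H](OO3)[C@@H]1OC(C)(C)O2)c1ccccc1
F3 | step 11 | [3,6-dihydroxy-1,2-(isopropylidenedioxy)cyclohex-4-en-1-yl]methyl benzoate, both hydroxyls anti to the acetonide | O=C(OC[C@@]12[C@@H](O)C=C[C@@H](O)[C@@H]1OC(C)(C)O2)c1ccccc1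
F4 | step 4 | (2S,5R,6S)-2-tert-butyl-6-(trimethylsilyloxy)-1,3-dioxaspiro[4.5]dec-7-en-4-one | O=C1O[C@@H](C(C)(C)C)O[C@@]12CCC=C[C@@H]2O[Si](C)(C)C
F5 | step 9 | (1R,2S)-1,2-dihydroxycyclohex-3-ene-1-carboxylic acid | OC(=O)[C@@]1(O)CCC=C[C@@H]1O
F6 | step 9 | 1,8-dihydroxy-4-iodo-6-oxabicyclo[3.2.1]octan-7-one (C7–O–C3 lactone, iodine at C4 anti to the lactone oxygen) | O=C1O[C@@H]2[C@@H](I)CC[C@@]1(O)[C@H]2O
F7 | step 9 | 1,8-dihydroxy-6-oxabicyclo[3.2.1]oct-3-en-7-one | O=C1O[C@@H]2C=CC[C@@]1(O)[C@H]2O
F8 | step 9 | methyl (1R,2S,3R)-1,2,3-trihydroxycyclohex-4-ene-1-carboxylate | COC(=O)[C@@]1(O)CC=C[C@@H](O)[C@@H]1O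
F9 | step 9 | methyl (1R,2S,3R)-3-hydroxy-1,2-(isopropylidenedioxy)cyclohex-4-ene-1-carboxylate | COC(=O)[C@@]12CC=C[C@@H](O)[C@@H]1OC(C)(C)O2
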